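**Retrosynthetic overview**

- Feature: in the ten-membered carbocycle (C1–C10) the isopropenyl group sits on C1, next to C10H2 and the oxygenated C9. This is read as the trace of a [2,3] shift in which C10 was a sulfonium ylide carbon and C1 the terminus of an S–C12H2–C11(CH3)=C1 allyl unit.
- Late stage: target 31 comes from acylation of O14, hydroxyl-directed epoxidation of C7=C8 (oxirane, second ring), acetylation of O9, reduction of the C9 ketone, and reductive removal of sulfur from C10.
- Ring formation: the ten-membered ring (first ring) is closed at C1–C10 by contraction of a thirteen-membered sulfonium ylide made from the achiral seco diazo ketone 22.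
- Precursor: 22 comes from methyl ketone 20 by diazo transfer (diazomethane on an unsaturated acid chloride would risk pyrazoline formation). The chain is built by a Baylis–Hillman/allylic transposition sequence (C7=C8), a Wittig reaction (C3=C4) and an E-allyl phenyl sulfide from 4-methylpent-3-en-1-ol.

Key step: step 13

**Remarks**

- Numbering used throughout: ring carbons C1–C10; C1 bears the isopropenyl group C11(=C12H2)C13H3, C4 bears C15O2Me, C8 bears C14H2O. Descriptors in the names of 23–31 refer to this numbering.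
- Assumption: the (S,S)-ligand in step 13 is taken to give the 1R product; if the sense of induction is the opposite, its antipode is used and nothing else changes.
- The tartrate in step 18 is chosen by analogy with geraniol, which with L-(+)-diethyl tartrate gives the (2S,3S)-epoxide: seen from the new oxygen, C7→C9→C14 run clockwise at C8 in both cases.
- Compounds 16 and 17 are racemic at the carbinol carbon C7, which becomes sp2 in step 9.

**Route**

Step 1
Reactants: 1 4-methylpent-3-en-1-ol
Product: 2 (E)-2-methylpent-2-ene-1,5-diol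
Conditions: SeO2 (0.5 equiv), t-BuOOH (3 equiv), salicylic acid (0.1 equiv), CH2Cl2, rt
Reagents that add atoms: tert-butyl hydroperoxide CC(C)(C)OO (oxygen, relayed by SeO2)
Why: SeO2 allylic oxidation (Riley type; ene reaction then [2,3] shift) attacks the methyl group trans to the chain at the more substituted alkene terminus and should give the E allylic alcohol.

Step 2
Reactants: 2 (E)-2-methylpent-2-ene-1,5-diol
Product: 3 (E)-5-chloro-4-methylpent-3-en-1-ol
Conditions: N-chlorosuccinimide (1.2 equiv), Me2S (1.3 equiv), CH2Cl2, −20 → 0 °C, aqueous work-up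
Reagents that add atoms: N-chlorosuccinimide O=C1CCC(=O)N1Cl
Why: Corey–Kim halogenation converts only the allylic alkoxysulfonium ion into the chloride by SN2 attack of chloride (E geometry kept), while the saturated primary one reverts to the alcohol on work-up.

Step 3
Reactants: 3 (E)-5-chloro-4-methylpent-3-en-1-ol; 4 thiophenol
Product: 5 (E)-4-methyl-5-(phenylsulfanyl)pent-3-en-1-ol
Conditions: K2CO3 (1.5 equiv), DMF, 0 °C → rt
Reagents that add atoms: none
Why: SN2 thioetherification of the unhindered primary allylic chloride by the soft thiolate should proceed without allylic shift or loss of E geometry.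

Step 4
Reactants: 6 2-(3-chloropropyl)-1,3-dioxolane
Product: 7 [3-(1,3-dioxolan-2-yl)propyl]triphenylphosphonium iodide
Conditions: PPh3 (1.1 equiv), NaI (1.1 equiv), MeCN, reflux
Reagents that add atoms: triphenylphosphine c1ccc(cc1)P(c1ccccc1)c1ccccc1; sodium iodide [Na+].[I-]
Why: Finkelstein exchange followed by SN2 quaternisation of PPh3 with the primary iodide is standard phosphonium salt formation, and the acetal is inert.

Step 5
Reactants: 7 [3-(1,3-dioxolan-2-yl)propyl]triphenylphosphonium iodide; 8 methyl chloroformate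
Product: 11 methyl 4-(1,3-dioxolan-2-yl)-2-(triphenyl-λ5-phosphanylidene)butanoate, via non-stabilised ylide 9 (not isolated), via acylphosphonium chloride 10 (not isolated)
Conditions: NaN(SiMe3)2 (1 equiv), THF, −78 → 0 °C; ClCO2Me (1 equiv), −78 °C; NaN(SiMe3)2 (1 equiv), −78 °C → rt
Reagents that add atoms: none
Why: C-acylation of a non-stabilised phosphorus ylide with a chloroformate, followed by deprotonation of the acidic acylphosphonium salt, is the standard way to an α-alkyl ester-stabilised Wittig ylide.

Step 6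
Reactants: 5 (E)-4-methyl-5-(phenylsulfanyl)pent-3-en-1-ol; 11 methyl 4-(1,3-dioxolan-2-yl)-2-(triphenyl-λ5-phosphanylidene)butanoate
Product: 13 methyl (2E,5E)-2-[2-(1,3-dioxolan-2-yl)ethyl]-6-methyl-7-(phenylsulfanyl)hepta-2,5-dienoate, via β,γ-unsaturated aldehyde 12 (not isolated)
Conditions: Dess–Martin periodinane (1.2 equiv), CH2Cl2, 0 °C; then 11 (2.5 equiv), rt → 40 °C
Reagents that add atoms: none
Why: Dess–Martin oxidation tolerates the aryl sulfide, and the sensitive skipped aldehyde is trapped in the same flask by a base-free Wittig reaction with the α-substituted stabilised ylide, which should place C2 trans to the ester (E at C3=C4).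

Step 7
Reactants: 13 methyl (2E,5E)-2-[2-(1,3-dioxolan-2-yl)ethyl]-6-methyl-7-(phenylsulfanyl)hepta-2,5-dienoate
Product: 14 methyl (2E,5E)-6-methyl-2-(3-oxopropyl)-7-(phenylsulfanyl)hepta-2,5-dienoate
Conditions: 2 M aq. HCl, THF, rt
Reagents that add atoms: water O
Why: Acid-catalysed acetal hydrolysis frees the C7 aldehyde; the enoate, the skipped diene and the allyl sulfide should be stable to dilute acid at room temperature.

Step 8
Reactants: 14 methyl (2E,5E)-6-methyl-2-(3-oxopropyl)-7-(phenylsulfanyl)hepta-2,5-dienoate; 15 methyl vinyl ketone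
Product: 16 methyl (2E,5E)-2-(3-hydroxy-4-methylidene-5-oxohexyl)-6-methyl-7-(phenylsulfanyl)hepta-2,5-dienoate (racemic)
Conditions: 1,4-diazabicyclo[2.2.2]octane (DABCO, 0.3 equiv), 15 (3 equiv), THF, rt
Reagents that add atoms: none
Why: The Morita–Baylis–Hillman reaction of an unhindered aliphatic aldehyde with methyl vinyl ketone forms C7–C8 and brings in C8, C9, C10 and C14 in one step; the trisubstituted enoate does not compete as acceptor.

Step 9
Reactants: 16 methyl (2E,5E)-2-(3-hydroxy-4-methylidene-5-oxohexyl)-6-methyl-7-(phenylsulfanyl)hepta-2,5-dienoate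
Product: 18 methyl (2E,5E)-2-[(3E)-4-(acetoxymethyl)-5-oxohex-3-en-1-yl]-6-methyl-7-(phenylsulfanyl)hepta-2,5-dienoate, via secondary acetate 17 (not isolated)
Conditions: Ac2O (1.5 equiv), Et3N, 4-(dimethylamino)pyridine (cat.), THF, 0 °C; then DABCO (0.3 equiv), 60 °C
Reagents that add atoms: acetic anhydride CC(=O)OC(C)=O
Why: The amine-catalysed 1,3-transposition of Baylis–Hillman acetates (SN2' addition of DABCO, return of acetate at the CH2 terminus) runs under thermodynamic control and should give the primary acetate with the trisubstituted E enone (C6 trans to the acetyl group).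

Step 10
Reactants: 18 methyl (2E,5E)-2-[(3E)-4-(acetoxymethyl)-5-oxohex-3-en-1-yl]-6-methyl-7-(phenylsulfanyl)hepta-2,5-dienoate
Product: 19 methyl (2E,5E)-2-[(3E)-4-(hydroxymethyl)-5-oxohex-3-en-1-yl]-6-methyl-7-(phenylsulfanyl)hepta-2,5-dienoate
Conditions: K2CO3 (0.2 equiv), MeOH, 0 °C
Reagents that add atoms: none
Why: Brief base-catalysed methanolysis cleaves the primary acetate, a known operation on rearranged Baylis–Hillman acetates; the methyl ester is degenerate in methanol.

Step 11
Reactants: 19 methyl (2E,5E)-2-[(3E)-4-(hydroxymethyl)-5-oxohex-3-en-1-yl]-6-methyl-7-(phenylsulfanyl)hepta-2,5-dienoate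
Product: 20 methyl (2E,5E)-2-[(3E)-4-(tert-butyldimethylsilyloxymethyl)-5-oxohex-3-en-1-yl]-6-methyl-7-(phenylsulfanyl)hepta-2,5-dienoate
Conditions: t-BuMe2SiCl (1.2 equiv), imidazole (2 equiv), DMF, 0 °C → rt
Reagents that add atoms: tert-butyldimethylsilyl chloride CC(C)(C)[Si](C)(C)Cl
Why: Standard silylation masks O14, which would otherwise trap the carbenoid by O–H insertion, with a group that can later be removed beside an acetate.

Step 12
Reactants: 20 methyl (2E,5E)-2-[(3E)-4-(tert-butyldimethylsilyloxymethyl)-5-oxohex-3-en-1-yl]-6-methyl-7-(phenylsulfanyl)hepta-2,5-dienoate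
Product: 22 methyl (2E,5E)-2-[(3E)-6-diazo-4-(tert-butyldimethylsilyloxymethyl)-5-oxohex-3-en-1-yl]-6-methyl-7-(phenylsulfanyl)hepta-2,5-dienoate, via trifluoroacetyl diketone 21 (not isolated)
Conditions: LiN(SiMe3)2 (1.1 equiv), THF, −78 °C; CF3CO2CH2CF3 (1.2 equiv); dilute HCl work-up; then MeSO2N3 (1.5 equiv), Et3N (1.5 equiv), H2O (1 equiv), MeCN, rt
Reagents that add atoms: methanesulfonyl azide CS(=O)(=O)N=[N+]=[N-]; 2,2,2-trifluoroethyl trifluoroacetate O=C(OCC(F)(F)F)C(F)(F)F (its trifluoroacetyl group is carried only by intermediate 21)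
Why: Kinetic α'-enolisation of the methyl ketone, trifluoroacetylation and detrifluoroacetylative diazo transfer is the established route to α'-diazo enones and avoids diazomethane, which would risk cycloaddition to the conjugated alkenes.

Step 13
Reactants: 22 methyl (2E,5E)-2-[(3E)-6-diazo-4-(tert-butyldimethylsilyloxymethyl)-5-oxohex-3-en-1-yl]-6-methyl-7-(phenylsulfanyl)hepta-2,5-dienoate
Product: 24 methyl (1R,3E,7E)-8-(tert-butyldimethylsilyloxymethyl)-9-oxo-10-(phenylsulfanyl)-1-(prop-1-en-2-yl)cyclodeca-3,7-diene-4-carboxylate (C10 epimers), via sulfonium ylide 23 (not isolated)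
Conditions: Cu(MeCN)4PF6 (5 mol%), 2,2'-isopropylidenebis[(4S)-4-tert-butyl-2-oxazoline] (6 mol%), CH2Cl2, 40 °C, 22 added over 12 h by syringe pump (final 1 mM)
Reagents that add atoms: none
Why: Proposed new method: the copper–bis(oxazoline) complex should decompose 22 to an electrophilic carbenoid at C10, the remote sulfide sulfur adds to it to give the keto-stabilised thirteen-membered sulfonium ylide 23, and a suprafacial [2,3] shift through a five-membered envelope (C10, S, C12, C11, C1) forms C1–C10 while S–C12 breaks and C11=C12 appears. The closest known reactions are the Doyle–Kirmse reaction of allyl sulfides with diazo carbonyl compounds, its copper–bis(oxazoline) and dirhodium asymmetric variants, and the ring-contracting [2,3] shifts of macrocyclic oxonium ylides made from diazo esters. The ten-membered ring is closed not by end-to-end C–C macrocyclisation but by three-atom contraction of the ylide ring, which itself closes by capture of the carbenoid by sulfur under high dilution, so that the entropic cost is paid in a fast heteroatom–carbenoid step. C1 is the only stereocentre that is kept (the C10 epimers converge in step 14), and it is controlled by the chiral catalyst, which selects one of the two enantiotopic lone pairs of sulfur or stays bound during the shift; the configuration at sulfur is then relayed to C1 through the envelope with S-phenyl exo, and the E geometry of C1=C11 fixes the positions of C2 and H. The step needs sulfur capture to outrun cyclopropanation, C–H insertion and dimerisation: the thioether is the best nucleophile present, the enoate is electron-poor, the E enone holds the carbenoid away from C5 and C6, and slow addition suppresses bimolecular paths.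

Step 14
Reactants: 24 methyl (1R,3E,7E)-8-(tert-butyldimethylsilyloxymethyl)-9-oxo-10-(phenylsulfanyl)-1-(prop-1-en-2-yl)cyclodeca-3,7-diene-4-carboxylate
Product: 25 methyl (1S,3E,7E)-8-(tert-butyldimethylsilyloxymethyl)-9-oxo-1-(prop-1-en-2-yl)cyclodeca-3,7-diene-4-carboxylate
Conditions: SmI2 (2.5 equiv), THF/MeOH 10:1, −78 °C
Reagents that add atoms: none
Why: Reductive cleavage of an α-heteroatom-substituted ketone by SmI2 (two one-electron transfers, then protonation of the samarium enolate at C10) is fast at −78 °C and should leave the enone, the enoate and the silyl ether untouched.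

Step 15
Reactants: 25 methyl (1S,3E,7E)-8-(tert-butyldimethylsilyloxymethyl)-9-oxo-1-(prop-1-en-2-yl)cyclodeca-3,7-diene-4-carboxylate
Product: 26 methyl (1S,3E,7E,9S)-8-(tert-butyldimethylsilyloxymethyl)-9-hydroxy-1-(prop-1-en-2-yl)cyclodeca-3,7-diene-4-carboxylate
Conditions: (R)-2-methyl-CBS-oxazaborolidine [(R)-1-methyl-3,3-diphenyltetrahydro-1H,3H-pyrrolo[1,2-c][1,3,2]oxazaborole] (1 equiv), catecholborane (1.8 equiv), toluene, −78 °C
Reagents that add atoms: none
Why: In the Corey–Bakshi–Shibata reduction the ketone binds the (R)-oxazaborolidine with the α-branched alkenyl carbon C8 as the large group and C10H2 as the small one, so hydride delivery should set 9S as with acyclic enones; catecholborane is chosen because it does not hydroborate the isopropenyl group.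

Step 16
Reactants: 26 methyl (1S,3E,7E,9S)-8-(tert-butyldimethylsilyloxymethyl)-9-hydroxy-1-(prop-1-en-2-yl)cyclodeca-3,7-diene-4-carboxylate
Product: 27 methyl (1S,3E,7E,9S)-9-acetoxy-8-(tert-butyldimethylsilyloxymethyl)-1-(prop-1-en-2-yl)cyclodeca-3,7-diene-4-carboxylate
Conditions: Ac2O, pyridine, 4-(dimethylamino)pyridine (cat.), CH2Cl2, 0 °C → rt
Reagents that add atoms: acetic anhydride CC(=O)OC(C)=O
Why: Acylation of the only free hydroxyl installs the C9 acetate of the target with retention and removes O9 as a competing directing group for the epoxidation.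

Step 17
Reactants: 27 methyl (1S,3E,7E,9S)-9-acetoxy-8-(tert-butyldimethylsilyloxymethyl)-1-(prop-1-en-2-yl)cyclodeca-3,7-diene-4-carboxylate
Product: 28 methyl (1S,3E,7E,9S)-9-acetoxy-8-(hydroxymethyl)-1-(prop-1-en-2-yl)cyclodeca-3,7-diene-4-carboxylate
Conditions: HF·pyridine, pyridine, THF, 0 °C
Reagents that add atoms: none
Why: Buffered fluoride cleaves the primary allylic silyl ether under mildly acidic conditions, under which 1,3-migration of the acetyl group from O9 to O14 should be slow.

Step 18
Reactants: 28 methyl (1S,3E,7E,9S)-9-acetoxy-8-(hydroxymethyl)-1-(prop-1-en-2-yl)cyclodeca-3,7-diene-4-carboxylate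
Product: 29 methyl (1S,3E,7R,8S,9S)-9-acetoxy-7,8-epoxy-8-(hydroxymethyl)-1-(prop-1-en-2-yl)cyclodec-3-ene-4-carboxylate
Conditions: Ti(OiPr)4 (0.2 equiv), L-(+)-diethyl tartrate [diethyl (2R,3R)-tartrate] (0.24 equiv), t-BuOOH (2 equiv, anhydrous), 4 Å molecular sieves, CH2Cl2, −20 °C
Reagents that add atoms: tert-butyl hydroperoxide CC(C)(C)OO
Why: Sharpless asymmetric epoxidation delivers oxygen from the titanium-bound O14 only to the allylic alcohol alkene (enoate and isopropenyl are spared), and L-(+)-tartrate should give the 7R,8S oxirane, the face that is also exposed when the C9 acetoxy group lies pseudo-equatorial on the E ring alkene.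

Step 19
Reactants: 29 methyl (1S,3E,7R,8S,9S)-9-acetoxy-7,8-epoxy-8-(hydroxymethyl)-1-(prop-1-en-2-yl)cyclodec-3-ene-4-carboxylate; 30 (R)-2-methylbutanoic acid
Product: 31 methyl (1S,3E,7R,8S,9S)-9-acetoxy-7,8-epoxy-8-{[(2R)-2-methylbutanoyl]oxymethyl}-1-(prop-1-en-2-yl)cyclodec-3-ene-4-carboxylate (CNP0352790.1)
Conditions: 30 (1.5 equiv), N-(3-dimethylaminopropyl)-N'-ethylcarbodiimide hydrochloride (1.6 equiv), 4-(dimethylamino)pyridine (0.2 equiv), CH2Cl2, 0 °C → rt
Reagents that add atoms: none
Why: Steglich-type carbodiimide esterification of the single primary hydroxyl at low temperature with catalytic acyl-transfer agent should attach the acid without epimerising its α-stereocentre or opening the oxirane.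

**Compound list**

1 | 4-methylpent-3-en-1-ol | CC(C)=CCCO | starting material
2 | (E)-2-methylpent-2-ene-1,5-diol | OC/C(C)=C/CCO | intermediate
3 | (E)-5-chloro-4-methylpent-3-en-1-ol | ClC/C(C)=C/CCO | intermediate
4 | thiophenol | Sc1ccccc1 | starting material
5 | (E)-4-methyl-5-(phenylsulfanyl)pent-3-en-1-ol | OCC/C=C(\C)CSc1ccccc1 | intermediate
6 | 2-(3-chloropropyl)-1,3-dioxolane | ClCCCC1OCCO1 | starting material
7 | [3-(1,3-dioxolan-2-yl)propyl]triphenylphosphonium iodide | [I-].C1COC(CCC[P+](c2ccccc2)(c2ccccc2)c2ccccc2)O1 | intermediate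
8 | methyl chloroformate | COC(Cl)=O | starting material
9 | [3-(1,3-dioxolan-2-yl)propylidene]triphenylphosphorane | C1COC(CCC=P(c2ccccc2)(c2ccccc2)c2ccccc2)O1 | intermediate (not isolated)
10 | [4-(1,3-dioxolan-2-yl)-1-methoxy-1-oxobutan-2-yl]triphenylphosphonium chloride | [Cl-].COC(=O)C(CCC1OCCO1)[P+](c1ccccc1)(c1ccccc1)c1ccccc1 | intermediate (not isolated)
11 | methyl 4-(1,3-dioxolan-2-yl)-2-(triphenyl-λ5-phosphanylidene)butanoate | COC(=O)C(CCC1OCCO1)=P(c1ccccc1)(c1ccccc1)c1ccccc1 | intermediate
12 | (E)-4-methyl-5-(phenylsulfanyl)pent-3-enal | O=CC/C=C(\C)CSc1ccccc1 | intermediate (not isolated)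
13 | methyl (2E,5E)-2-[2-(1,3-dioxolan-2-yl)ethyl]-6-methyl-7-(phenylsulfanyl)hepta-2,5-dienoate | COC(=O)/C(CCC1OCCO1)=C/C/C=C(\C)CSc1ccccc1 | intermediate
14 | methyl (2E,5E)-6-methyl-2-(3-oxopropyl)-7-(phenylsulfanyl)hepta-2,5-dienoate | COC(=O)/C(CCC=O)=C/C/C=C(\C)CSc1ccccc1 | intermediate
15 | methyl vinyl ketone (but-3-en-2-one) | CC(=O)C=C | starting material
16 | methyl (2E,5E)-2-(3-hydroxy-4-methylidene-5-oxohexyl)-6-methyl-7-(phenylsulfanyl)hepta-2,5-dienoate (racemic) | COC(=O)/C(CCC(O)C(=C)C(C)=O)=C/C/C=C(\C)CSc1ccccc1 | intermediate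
17 | methyl (2E,5E)-2-(3-acetoxy-4-methylidene-5-oxohexyl)-6-methyl-7-(phenylsulfanyl)hepta-2,5-dienoate (racemic) | COC(=O)/C(CCC(OC(C)=O)C(=C)C(C)=O)=C/C/C=C(\C)CSc1ccccc1 | intermediate (not isolated)
18 | methyl (2E,5E)-2-[(3E)-4-(acetoxymethyl)-5-oxohex-3-en-1-yl]-6-methyl-7-(phenylsulfanyl)hepta-2,5-dienoate | CC(=O)/C(COC(C)=O)=C/CC/C(C(=O)OC)=C\C/C=C(\C)CSc1ccccc1 | intermediate
19 | methyl (2E,5E)-2-[(3E)-4-(hydroxymethyl)-5-oxohex-3-en-1-yl]-6-methyl-7-(phenylsulfanyl)hepta-2,5-dienoate | CC(=O)/C(CO)=C/CC/C(C(=O)OC)=C\C/C=C(\C)CSc1ccccc1 | intermediate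
20 | methyl (2E,5E)-2-[(3E)-4-(tert-butyldimethylsilyloxymethyl)-5-oxohex-3-en-1-yl]-6-methyl-7-(phenylsulfanyl)hepta-2,5-dienoate | CC(=O)/C(CO[Si](C)(C)C(C)(C)C)=C/CC/C(C(=O)OC)=C\C/C=C(\C)CSc1ccccc1 | intermediate
21 | methyl (2E,5E)-2-[(3E)-4-(tert-butyldimethylsilyloxymethyl)-8,8,8-trifluoro-5,7-dioxooct-3-en-1-yl]-6-methyl-7-(phenylsulfanyl)hepta-2,5-dienoate | O=C(C(F)(F)F)CC(=O)/C(CO[Si](C)(C)C(C)(C)C)=C/CC/C(C(=O)OC)=C\C/C=C(\C)CSc1ccccc1 | intermediate (not isolated)
22 | methyl (2E,5E)-2-[(3E)-6-diazo-4-(tert-butyldimethylsilyloxymethyl)-5-oxohex-3-en-1-yl]-6-methyl-7-(phenylsulfanyl)hepta-2,5-dienoate (seco diazo ketone) | [N-]=[N+]=CC(=O)/C(CO[Si](C)(C)C(C)(C)C)=C/CC/C(C(=O)OC)=C\C/C=C(\C)CSc1ccccc1 | intermediate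
23 | thirteen-membered S-phenyl sulfonium ylide (ring S, C10, C9–C1, C11, C12; carbanion at C10 between S and the C9 ketone) | [CH-]1C(=O)/C(CO[Si](C)(C)C(C)(C)C)=C/CC/C(C(=O)OC)=C\C/C=C(\C)C[S+]1c1ccccc1 | intermediate (not isolated)
24 | methyl (1R,3E,7E)-8-(tert-butyldimethylsilyloxymethyl)-9-oxo-10-(phenylsulfanyl)-1-(prop-1-en-2-yl)cyclodeca-3,7-diene-4-carboxylate (C10 unassigned) | C=C(C)[C@H]1C/C=C(/C(=O)OC)CC/C=C(\CO[Si](C)(C)C(C)(C)C)C(=O)C1Sc1ccccc1 | intermediate
25 | methyl (1S,3E,7E)-8-(tert-butyldimethylsilyloxymethyl)-9-oxo-1-(prop-1-en-2-yl)cyclodeca-3,7-diene-4-carboxylate | C=C(C)[C@H]1C/C=C(/C(=O)OC)CC/C=C(\CO[Si](C)(C)C(C)(C)C)C(=O)C1 | intermediate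
26 | methyl (1S,3E,7E,9S)-8-(tert-butyldimethylsilyloxymethyl)-9-hydroxy-1-(prop-1-en-2-yl)cyclodeca-3,7-diene-4-carboxylate | C=C(C)[C@H]1C/C=C(/C(=O)OC)CC/C=C(\CO[Si](C)(C)C(C)(C)C)[C@@H](O)C1 | intermediate
27 | methyl (1S,3E,7E,9S)-9-acetoxy-8-(tert-butyldimethylsilyloxymethyl)-1-(prop-1-en-2-yl)cyclodeca-3,7-diene-4-carboxylate | C=C(C)[C@H]1C/C=C(/C(=O)OC)CC/C=C(\CO[Si](C)(C)C(C)(C)C)[C@@H](OC(C)=O)C1 | intermediate
28 | methyl (1S,3E,7E,9S)-9-acetoxy-8-(hydroxymethyl)-1-(prop-1-en-2-yl)cyclodeca-3,7-diene-4-carboxylate | C=C(C)[C@H]1C/C=C(/C(=O)OC)CC/C=C(\CO)[C@@H](OC(C)=O)C1 | intermediate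
29 | methyl (1S,3E,7R,8S,9S)-9-acetoxy-7,8-epoxy-8-(hydroxymethyl)-1-(prop-1-en-2-yl)cyclodec-3-ene-4-carboxylate | C=C(C)[C@H]1C/C=C(/C(=O)OC)CC[C@H]2O[C@]2(CO)[C@@H](OC(C)=O)C1 | intermediate
30 | (R)-2-methylbutanoic acid | CC[C@@H](C)C(=O)O | starting material
31 | methyl (1S,3E,7R,8S,9S)-9-acetoxy-7,8-epoxy-8-{[(2R)-2-methylbutanoyl]oxymethyl}-1-(prop-1-en-2-yl)cyclodec-3-ene-4-carboxylate (CNP0352790.1) | C=C(C)[C@H]1C/C=C(/C(=O)OC)CC[C@H]2O[C@]2(COC(=O)[C@H](C)CC)[C@@H](OC(C)=O)C1 | target

**Step count**

Total: 19 steps. Longest linear sequence: 17 steps (steps 1–3, then 6–19); the ylide branch (steps 4–5) joins at step 6.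

**Steps most likely to fail**

1. Step 13 (Proposed new method). What may go wrong is weak discrimination between the two lone pairs of sulfur, or loss of catalyst control once the ylide is free, so that C1 forms with low enantiomeric excess; oligomerisation at the carbenoid stage would add to this. The fallback gives up asymmetric catalysis and resolves through diastereomers, using known chemistry. It sets out from 22, which is cyclised with achiral Rh2(OAc)4 (1 mol%, CH2Cl2, 40 °C, slow addition), the non-asymmetric intramolecular carbenoid/sulfonium ylide/[2,3] sequence, to give the racemic α-phenylsulfanyl enone F1. SmI2 as in step 14 should give the racemic ketone F2. Reduction with the (R)-oxazaborolidine and catecholborane as in step 15 should turn the two enantiomers into diastereomers, 26 and the (1R,9S)-alcohol F3, which are separated by chromatography. The fallback returns to the route at 26.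

2. Step 18. What may go wrong is slow or face-unselective oxygen transfer, because the titanium–tartrate complex has to bind a hindered 2,3-disubstituted allylic alcohol held in a ten-membered ring whose exposed alkene face may not be the one the tartrate prefers; the titanium alkoxide could also promote acetyl migration from O9 to O14. The fallback replaces reagent control by substrate control. It sets out from 28, which is epoxidised with VO(acac)2 (5 mol%) and t-BuOOH in toluene at 0 °C; the vanadate ester of O14 should deliver oxygen to the peripheral face of the E-configured C7=C8 bond in the conformer with the C9 acetoxy group pseudo-equatorial. It returns to the route at 29 and makes no new compound.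

3. Step 15. What may go wrong is poor diastereofacial selectivity of hydride delivery, if the conformation of the ten-membered enone overrides the oxazaborolidine, or competing 1,4-reduction. The fallback is an unselective reduction followed by stereochemical correction. It sets out from 25, which under Luche conditions (NaBH4, CeCl3·7H2O, MeOH, −40 °C) should give 26 together with its C9 epimer, the (1S,9R)-alcohol F4. After chromatographic separation 26 goes on to step 16. F4 is converted by a Mitsunobu reaction with acetic acid (PPh3, diisopropyl azodicarboxylate, THF, 0 °C), with inversion at C9, directly into acetate 27, where it rejoins the route.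

**Further compounds**

F1 | step 13 | racemic methyl (3E,7E)-8-(tert-butyldimethylsilyloxymethyl)-9-oxo-10-(phenylsulfanyl)-1-(prop-1-en-2-yl)cyclodeca-3,7-diene-4-carboxylate | C=C(C)C1C/C=C(/C(=O)OC)CC/C=C(\CO[Si](C)(C)C(C)(C)C)C(=O)C1Sc1ccccc1
F2 | step 13 | racemic methyl (3E,7E)-8-(tert-butyldimethylsilyloxymethyl)-9-oxo-1-(prop-1-en-2-yl)cyclodeca-3,7-diene-4-carboxylate | C=C(C)C1C/C=C(/C(=O)OC)CC/C=C(\CO[Si](C)(C)C(C)(C)C)C(=O)C1
F3 | step 13 | methyl (1R,3E,7E,9S)-8-(tert-butyldimethylsilyloxymethyl)-9-hydroxy-1-(prop-1-en-2-yl)cyclodeca-3,7-diene-4-carboxylate | C=C(C)[C@@H]1C/C=C(/C(=O)OC)CC/C=C(\CO[Si](C)(C)C(C)(C)C)[C@@H](O)C1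
F4 | step 15 | methyl (1S,3E,7E,9R)-8-(tert-butyldimethylsilyloxymethyl)-9-hydroxy-1-(prop-1-en-2-yl)cyclodeca-3,7-diene-4-carboxylate | C=C(C)[C@H]1C/C=C(/C(=O)OC)CC/C=C(\CO[Si](C)(C)C(C)(C)C)[C@H](O)C1
F0 | step 18 | none | none
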